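**Plan**
Locants: chromone O1–C8a (heptyl on C5, OH on C7); methylene C9 on C2; benzoate ring C1'–C6' (C9 on C1'; OH on C2', C3', C5'; H on C4'; CO2H on C6').
Cuts: C9–C2 (toluic acid carbanion + 2-sulfonylchromone); then C1'–C6' (aldol of a triketo ester stored as a 4-pyranone); then C5'–C6' (acetate enolate equivalent + maltol C6).
Chromone half: cut O1–C2 and C2–C3 (CS2 supplies C2) and C4–C4a (C-acetylation of 5-heptylresorcinol).
Enabling feature: C9–C1'–C2'(O)–C3'(O) is the methyl–C2–C3(O)–C4(=O) array of maltol, and the 1,3-oxygens on C3' and C5' with the carboxyl on C6' are a folded β-keto ester chain.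
Forward: maltol → pyranonylacetate → benzoate ring (first ring); 5-heptylresorcinol → chromone pyranone ring (second ring); union at C9–C2; four benzyl groups removed last.
Stereochemistry: the target has no stereocentre; the sp3 centres of 5 and 7 are racemic and transient.

Key step: step 4

Remark on the chemistry: benzyl replaces methyl on every oxygen so that the oxidation-prone 2',3',5'-trihydroxy ring is unveiled by neutral hydrogenolysis; silyl ketene acetal 3 (the O-silyl enolate of methyl acetate) and the LiN(i-Pr)2 solution are taken as purchased reagents.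

**Route**

Step 1
Reactants: 1 maltol
Product: 2 3-(benzyloxy)-2-methyl-4H-pyran-4-one
Conditions: BnBr, K2CO3, DMF, 60 °C
Reagents that add atoms: benzyl bromide, BrCc1ccccc1
Why: Williamson O-alkylation of the acidic enolic hydroxyl of maltol is routine and leaves the pyranone untouched.

Step 2
Reactants: 2 3-(benzyloxy)-2-methyl-4H-pyran-4-one; 3 tert-butyl[(1-methoxyethenyl)oxy]dimethylsilane
Product: 5 racemic methyl 2-{5-(benzyloxy)-4-[(tert-butyldimethylsilyl)oxy]-6-methyl-2H-pyran-2-yl}acetate, via siloxypyrylium triflate 4 (not isolated)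
Conditions: TBSOTf (1.1 equiv), CH2Cl2, rt; then 3, 2,6-lutidine, −78 °C to 0 °C; cold aq. NaHCO3, crude product used directly
Reagents that add atoms: tert-butyldimethylsilyl triflate, CC(C)(C)[Si](C)(C)OS(=O)(=O)C(F)(F)F
Why: O-silylation should turn the pyranone into a 4-siloxypyrylium ion, to which the ketene silyl acetal adds in Mukaiyama–Michael fashion at the unsubstituted C6 (the other α-carbon carries the methyl group next to the benzyloxy group); the new sp3 centre is racemic and is erased in step 3.

Step 3
Reactants: 5 racemic methyl 2-{5-(benzyloxy)-4-[(tert-butyldimethylsilyl)oxy]-6-methyl-2H-pyran-2-yl}acetate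
Product: 6 methyl 2-[5-(benzyloxy)-6-methyl-4-oxo-4H-pyran-2-yl]acetate
Conditions: DDQ (1.1 equiv), CH2Cl2, 0 °C to rt; aq. NaHCO3
Reagents that add atoms: none
Why: Quinone dehydrogenation of a silyl dienol ether: DDQ should take hydride from the ring CH that is allylic and α to the ring oxygen, and loss of the silyl group on work-up returns the 4-pyranone, as in the known conversion of such pyrylium adducts into 2-substituted pyranones and chromones.

Step 4
Reactants: 6 methyl 2-[5-(benzyloxy)-6-methyl-4-oxo-4H-pyran-2-yl]acetate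
Product: 8 methyl 3-(benzyloxy)-4,6-dihydroxy-2-methylbenzoate, via triketo ester 7 (not isolated)
Conditions: KOH (5 equiv), MeOH–H2O, 0 °C to rt; then 1 M HCl to pH 7, 40 °C; then HCl to pH 3
Reagents that add atoms: none
Why: Hydroxide should add to the methyl-bearing C1' of the pyranone (the C5' end is masked as the side-chain dienolate) and open the ring to the enolates of triketo ester 7; once the medium is brought to neutrality the ester-flanked C6' carbanion adds to the C1' ketone, and loss of the oxygen just introduced as water followed by enolisation gives the resorcylate. The closest known reactions are the alkali-induced conversion of 2,6-dimethyl-4-pyranone into orcinol and the aldol-type cyclisation of 3,5,7-triketo acids and esters and of 4-pyranon-2-ylacetates to orsellinates. The benzoate ring closes in a 6-(enolexo)-exo-trig aldol mode that forms C1'–C6'. No stereocentre is created, and the C2' stereocentre of 7 becomes an sp2 ring carbon. The step needs fold selectivity: the C6' methylene between ester and ketone is far more acidic than the C9 methyl, so closure C6'→C1' should beat C9→C5'. The Claisen mode (C2' onto the ester carbonyl) would create a quaternary, non-aromatisable carbon at the benzyloxy-bearing C2' and is further held back by leaving the strongly basic regime before cyclisation.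

Step 5
Reactants: 8 methyl 3-(benzyloxy)-4,6-dihydroxy-2-methylbenzoate
Product: 9 methyl 3,4,6-tris(benzyloxy)-2-methylbenzoate
Conditions: BnBr (2.5 equiv), K2CO3, DMF, 70 °C
Reagents that add atoms: benzyl bromide, BrCc1ccccc1
Why: Williamson etherification; the chelated hydroxyl ortho to the ester needs DMF and warming, which the ester and the existing benzyl ether tolerate.

Step 6
Reactants: 9 methyl 3,4,6-tris(benzyloxy)-2-methylbenzoate
Product: 10 3,4,6-tris(benzyloxy)-2-methylbenzoic acid
Conditions: KOH, DMSO–H2O, 90 °C; then aq. HCl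
Reagents that add atoms: potassium hydroxide, [K+].[OH-]
Why: Saponification of a di-ortho-substituted benzoate is slow but should go cleanly with hydroxide in hot aqueous DMSO, and aryl benzyl ethers are inert to it.

Step 7
Reactants: 11 5-heptylresorcinol
Product: 12 1-(2-heptyl-4,6-dihydroxyphenyl)ethan-1-one
Conditions: AcOH, BF3·OEt2, 90 °C; then aq. NaOAc
Reagents that add atoms: acetic acid, CC(=O)O
Why: BF3-promoted Friedel–Crafts (Nencki-type) C-acylation of a 5-alkylresorcinol goes at C4, para to one hydroxyl and ortho to the other, as with orcinol and olivetol, and chelation of the product to boron should prevent a second acylation.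

Step 8
Reactants: 12 1-(2-heptyl-4,6-dihydroxyphenyl)ethan-1-one
Product: 13 1-[4-(benzyloxy)-2-heptyl-6-hydroxyphenyl]ethan-1-one
Conditions: BnBr (1.05 equiv), K2CO3, acetone, reflux
Reagents that add atoms: benzyl bromide, BrCc1ccccc1
Why: Williamson etherification selects the para hydroxyl because the ortho hydroxyl is hydrogen-bonded to the acetyl carbonyl.

Step 9
Reactants: 13 1-[4-(benzyloxy)-2-heptyl-6-hydroxyphenyl]ethan-1-one
Product: 14 7-(benzyloxy)-5-heptyl-4-hydroxy-2H-chromene-2-thione
Conditions: KOt-Bu (3 equiv), CS2, toluene, 10 °C to rt; then aq. HCl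
Reagents that add atoms: carbon disulfide, S=C=S
Why: The ketone enolate adds to CS2 and the neighbouring phenoxide closes onto the dithiocarboxylate carbon with loss of hydrosulfide (6-exo-trig addition–elimination), the established route from 2-hydroxyacetophenones to 4-hydroxy-2H-chromene-2-thiones.

Step 10
Reactants: 14 7-(benzyloxy)-5-heptyl-4-hydroxy-2H-chromene-2-thione
Product: 15 7-(benzyloxy)-5-heptyl-2-(methylsulfanyl)-4H-chromen-4-one
Conditions: MeI, K2CO3, acetone, reflux
Reagents that add atoms: iodomethane, CI
Why: S-alkylation of the soft thione sulfur is preferred over O-alkylation and shifts the tautomer to the 2-alkylthio-4-chromone, as known for this heterocycle.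

Step 11
Reactants: 15 7-(benzyloxy)-5-heptyl-2-(methylsulfanyl)-4H-chromen-4-one
Product: 16 7-(benzyloxy)-5-heptyl-2-(methanesulfonyl)-4H-chromen-4-one
Conditions: mCPBA (2.3 equiv), CH2Cl2, 0 °C to rt
Reagents that add atoms: 3-chloroperoxybenzoic acid, OOC(=O)c1cccc(Cl)c1
Why: Peracid oxidation of the sulfide through the sulfoxide to the sulfone is standard, and the electron-poor C2=C3 bond and the benzyl ether should not be attacked.

Step 12
Reactants: 10 3,4,6-tris(benzyloxy)-2-methylbenzoic acid; 16 7-(benzyloxy)-5-heptyl-2-(methanesulfonyl)-4H-chromen-4-one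
Product: 18 3,4,6-tris(benzyloxy)-2-{[7-(benzyloxy)-5-heptyl-4-oxo-4H-chromen-2-yl]methyl}benzoic acid, via dilithiated benzoate 17 (not isolated)
Conditions: 10 (2.2 equiv), LiN(i-Pr)2 (4.5 equiv), THF, −78 to −20 °C; then 16 (1.0 equiv), −78 °C; aq. HCl to pH 3
Reagents that add atoms: none
Why: Proposed new method: LiN(i-Pr)2 should doubly deprotonate 10 to the laterally lithiated benzoate 17 (established lateral lithiation of o-toluic acids), whose benzylic carbanion is expected to add to C2 of 16, the β-carbon of an enone that also carries the sulfonyl group, after which the C3 enolate expels methanesulfinate (addition–elimination at a vinylic carbon); the closest known reactions are the displacement of 2-sulfinyl and 2-sulfonyl groups of chromones by amines and phenoxides and the substitution of heteroaryl methyl sulfones by organolithium and Grignard reagents; the carboxylate cannot be attacked by the chromone enolate (an ester could undergo Claisen ring closure from C3), the peri heptyl group shields the C4 carbonyl from 1,2-addition, and the second equivalent of 17 takes up the acidic C9 proton of the product.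

Step 13
Reactants: 18 3,4,6-tris(benzyloxy)-2-{[7-(benzyloxy)-5-heptyl-4-oxo-4H-chromen-2-yl]methyl}benzoic acid
Product: 19 2-[(5-heptyl-7-hydroxy-4-oxo-4H-chromen-2-yl)methyl]-3,4,6-trihydroxybenzoic acid
Conditions: H2 (1 atm), 10% Pd/C, EtOAc–MeOH, rt, degassed solvents, argon work-up
Reagents that add atoms: none
Why: Hydrogenolysis of aryl benzyl ethers over Pd/C is fast and neutral, the chromone C2=C3 bond (a vinylogous ester) should be reduced far more slowly, and the absence of acid, base and heat protects the decarboxylation-prone and air-sensitive trihydroxybenzoic acid.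

**Compound list**
1 | maltol (3-hydroxy-2-methyl-4H-pyran-4-one) | Cc1occc(=O)c1O | starting material
2 | 3-(benzyloxy)-2-methyl-4H-pyran-4-one | Cc1occc(=O)c1OCc1ccccc1 | intermediate
3 | tert-butyl[(1-methoxyethenyl)oxy]dimethylsilane | C=C(OC)O[Si](C)(C)C(C)(C)C | starting material
4 | 3-(benzyloxy)-4-[(tert-butyldimethylsilyl)oxy]-2-methylpyrylium triflate | Cc1[o+]ccc(O[Si](C)(C)C(C)(C)C)c1OCc1ccccc1.[O-]S(=O)(=O)C(F)(F)F | intermediate
5 | methyl 2-{5-(benzyloxy)-4-[(tert-butyldimethylsilyl)oxy]-6-methyl-2H-pyran-2-yl}acetate, racemic | COC(=O)CC1C=C(O[Si](C)(C)C(C)(C)C)C(OCc2ccccc2)=C(C)O1 | intermediate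
6 | methyl 2-[5-(benzyloxy)-6-methyl-4-oxo-4H-pyran-2-yl]acetate | COC(=O)Cc1cc(=O)c(OCc2ccccc2)c(C)o1 | intermediate
7 | methyl 6-(benzyloxy)-3,5,7-trioxooctanoate, racemic, present as its potassium enolates | COC(=O)CC(=O)CC(=O)C(OCc1ccccc1)C(C)=O | intermediate
8 | methyl 3-(benzyloxy)-4,6-dihydroxy-2-methylbenzoate | COC(=O)c1c(C)c(OCc2ccccc2)c(O)cc1O | intermediate
9 | methyl 3,4,6-tris(benzyloxy)-2-methylbenzoate | COC(=O)c1c(C)c(OCc2ccccc2)c(OCc2ccccc2)cc1OCc1ccccc1 | intermediate
10 | 3,4,6-tris(benzyloxy)-2-methylbenzoic acid | Cc1c(OCc2ccccc2)c(OCc2ccccc2)cc(OCc2ccccc2)c1C(=O)O | intermediate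
11 | 5-heptylresorcinol (5-heptylbenzene-1,3-diol) | CCCCCCCc1cc(O)cc(O)c1 | starting material
12 | 1-(2-heptyl-4,6-dihydroxyphenyl)ethan-1-one | CCCCCCCc1cc(O)cc(O)c1C(C)=O | intermediate
13 | 1-[4-(benzyloxy)-2-heptyl-6-hydroxyphenyl]ethan-1-one | CCCCCCCc1cc(OCc2ccccc2)cc(O)c1C(C)=O | intermediate
14 | 7-(benzyloxy)-5-heptyl-4-hydroxy-2H-chromene-2-thione | CCCCCCCc1cc(OCc2ccccc2)cc2oc(=S)cc(O)c12 | intermediate
15 | 7-(benzyloxy)-5-heptyl-2-(methylsulfanyl)-4H-chromen-4-one | CCCCCCCc1cc(OCc2ccccc2)cc2oc(SC)cc(=O)c12 | intermediate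
16 | 7-(benzyloxy)-5-heptyl-2-(methanesulfonyl)-4H-chromen-4-one | CCCCCCCc1cc(OCc2ccccc2)cc2oc(S(C)(=O)=O)cc(=O)c12 | intermediate
17 | lithium 3,4,6-tris(benzyloxy)-2-(lithiomethyl)benzoate | [Li+].[Li+].[CH2-]c1c(OCc2ccccc2)c(OCc2ccccc2)cc(OCc2ccccc2)c1C([O-])=O | intermediate
18 | 3,4,6-tris(benzyloxy)-2-{[7-(benzyloxy)-5-heptyl-4-oxo-4H-chromen-2-yl]methyl}benzoic acid | CCCCCCCc1cc(OCc2ccccc2)cc2oc(Cc3c(OCc4ccccc4)c(OCc4ccccc4)cc(OCc4ccccc4)c3C(=O)O)cc(=O)c12 | intermediate
19 | 2-[(5-heptyl-7-hydroxy-4-oxo-4H-chromen-2-yl)methyl]-3,4,6-trihydroxybenzoic acid | CCCCCCCc1cc(O)cc2oc(Cc3c(O)c(O)cc(O)c3C(=O)O)cc(=O)c12 | target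

**Count**
Total steps: 13. Longest linear sequence: 8 steps (steps 1–6, 12 and 13 from maltol); the chromone branch (steps 7–11) joins at step 12.

**Steps most likely to fail**

Step 12. Proton transfer from the methylsulfonyl group or from the C9 methylene of the product to the benzylic carbanion may outrun addition at C2, and 1,2-addition at C4 may compete. The fallback uses only established reactions, sets out from 10 and 13 and returns at 18. Acid 10 is dilithiated with LiN(i-Pr)2 as before and quenched with dimethyl carbonate to give the homophthalic half-ester 3,4,6-tris(benzyloxy)-2-(2-methoxy-2-oxoethyl)benzoic acid F1. The lithium dianion of acetophenone 13 (LiN(SiMe3)2, THF, −78 °C to rt) is then condensed with the lithium carboxylate of F1 in a Claisen acylation. This gives the diketone 3,4,6-tris(benzyloxy)-2-{4-[4-(benzyloxy)-2-heptyl-6-hydroxyphenyl]-2,4-dioxobutyl}benzoic acid F2; the carboxylate again keeps the benzoate carbon from acting as an electrophile. Acid-catalysed cyclodehydration of F2 (TsOH, AcOH, 60 °C), the classical closure of an o-hydroxyaryl 1,3-diketone, should then give chromone 18.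

Step 4. Under strong base the C2' carbanion may attack the ester carbonyl (Claisen mode) and the product may then lose its acetyl group; hydroxide may also cleave the triketone, or the chain may fold the other way. The fallback runs the same C1'–C6' closure at the carboxylate level, where no ester electrophile exists; it sets out from 6 and returns at 10. Ester 6 is saponified cold (LiOH, THF–H2O, 0 °C) to 2-[5-(benzyloxy)-6-methyl-4-oxo-4H-pyran-2-yl]acetic acid F3. F3 is opened with 2 M aqueous KOH at rt and the solution is brought to pH 5–6, where the triketo acid should cyclise to 3-(benzyloxy)-4,6-dihydroxy-2-methylbenzoic acid F4, as triketo acids are known to do. Exhaustive benzylation (BnBr, K2CO3, DMF) gives benzyl 3,4,6-tris(benzyloxy)-2-methylbenzoate F5, and saponification (KOH, DMSO–H2O, 90 °C) gives acid 10.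

Step 3. Hydride abstraction by DDQ may be slow, so that hydrolysis of the silyl dienol ether or oxidation at the benzyl ether takes over. The fallback replaces dehydrogenation by selenoxide elimination; it sets out from 5 and returns at 6. Silyl enol ether 5 is treated with PhSeCl (CH2Cl2, −78 °C) to give methyl 2-[5-(benzyloxy)-6-methyl-4-oxo-3-(phenylselanyl)-3,4-dihydro-2H-pyran-2-yl]acetate F6 (racemic, diastereomers equilibrate through the enol). Oxidation with H2O2 and pyridine at 0 °C should trigger syn-elimination of the selenoxide toward the ring CH and deliver pyranone 6.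

**Further compounds**
F1 | step 12 | 3,4,6-tris(benzyloxy)-2-(2-methoxy-2-oxoethyl)benzoic acid | COC(=O)Cc1c(OCc2ccccc2)c(OCc2ccccc2)cc(OCc2ccccc2)c1C(=O)O
F2 | step 12 | 3,4,6-tris(benzyloxy)-2-{4-[4-(benzyloxy)-2-heptyl-6-hydroxyphenyl]-2,4-dioxobutyl}benzoic acid | CCCCCCCc1cc(OCc2ccccc2)cc(O)c1C(=O)CC(=O)Cc1c(OCc2ccccc2)c(OCc2ccccc2)cc(OCc2ccccc2)c1C(=O)O
F3 | step 4 | 2-[5-(benzyloxy)-6-methyl-4-oxo-4H-pyran-2-yl]acetic acid | OC(=O)Cc1cc(=O)c(OCc2ccccc2)c(C)o1
F4 | step 4 | 3-(benzyloxy)-4,6-dihydroxy-2-methylbenzoic acid | Cc1c(OCc2ccccc2)c(O)cc(O)c1C(=O)O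
F5 | step 4 | benzyl 3,4,6-tris(benzyloxy)-2-methylbenzoate | Cc1c(OCc2ccccc2)c(OCc2ccccc2)cc(OCc2ccccc2)c1C(=O)OCc1ccccc1
F6 | step 3 | methyl 2-[5-(benzyloxy)-6-methyl-4-oxo-3-(phenylselanyl)-3,4-dihydro-2H-pyran-2-yl]acetate, racemic | COC(=O)CC1OC(C)=C(OCc2ccccc2)C(=O)C1[Se]c1ccccc1
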